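**Strategy.** Ring B holds an enoate retron (the C17 carbinol on the C7=C8 alkene, labdane numbering), and the ring-fusion bond C5–C10 links a methyl-bearing quaternary carbon to a carbon β to C7. Both rings are therefore closed from an acyclic chain in one flask: hydrogen-atom transfer to a C10=C20 methylene gives the tertiary C10 radical, which adds 6-exo to C5 of an enal (ring A, C5–C10), and the C7 aldehyde so released is olefinated by a C8 phosphonoacetate (ring B, C7=C8). The precursor is an acyclic enal–alkene–phosphonoacetate whose single stereocentre C9 and ten carbons come from (R)-limonene; the protected ω-hydroxy acid is esterified last.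

Key step: step 11

Remark: labdane numbering is used throughout (C17 = CH2OH carbon on C8, C20 = methyl on C10, C15 = carbon bearing the ester oxygen); the acyl group is read as 32-hydroxydotriacontanoyl, and compounds 1, 2, 7 and 26 are taken as commercial.

**Step 1**
Reactants: 1 ethyl 2-methylpropanoate; 2 1,2-dibromoethane
Product: 4 ethyl 4-bromo-2,2-dimethylbutanoate, via lithium ester enolate 3 (not isolated)
Conditions: LiN(i-Pr)2, THF, −78 °C; then 2 (3 equiv), −78 → 23 °C
Reagents that add atoms: none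
Why: SN2 alkylation of the hindered ester enolate by excess dibromide should stop at monoalkylation because the product has no α-hydrogen.

**Step 2**
Reactants: 4 ethyl 4-bromo-2,2-dimethylbutanoate
Product: 5 4-bromo-2,2-dimethylbutan-1-ol
Conditions: i-Bu2AlH (2.5 equiv), CH2Cl2, −78 → 0 °C
Reagents that add atoms: none
Why: The aluminium hydride reduces the ester to the primary alcohol and should leave the primary bromide untouched at low temperature.

**Step 3**
Reactants: 5 4-bromo-2,2-dimethylbutan-1-ol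
Product: 6 (4-bromo-2,2-dimethylbutoxy)(tert-butyl)dimethylsilane
Conditions: TBSCl, imidazole, CH2Cl2, 0 → 23 °C
Reagents that add atoms: tert-butyldimethylsilyl chloride, CC(C)(C)[Si](C)(C)Cl
Why: Imidazole-promoted silylation of the neopentyl alcohol is mild enough to avoid cyclisation of the bromo alcohol to the tetrahydrofuran.

**Step 4**
Reactants: 7 (R)-(+)-limonene; 6 (4-bromo-2,2-dimethylbutoxy)(tert-butyl)dimethylsilane
Product: 9 tert-butyl({2,2-dimethyl-6-[(1R)-4-methylcyclohex-3-en-1-yl]hept-6-en-1-yl}oxy)dimethylsilane, via 10-lithiolimonene 8 (not isolated)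
Conditions: n-BuLi, TMEDA, 7 (excess), 23 °C; then 6, THF, −78 → 23 °C
Reagents that add atoms: none
Why: Allylic metalation of limonene at the isopropenyl methyl gives a 2-substituted allyllithium with two equivalent CH2 termini, whose SN2 alkylation by the primary bromide forms the C1–C2 bond without touching the future C9 stereocentre.

**Step 5**
Reactants: 9 tert-butyl({2,2-dimethyl-6-[(1R)-4-methylcyclohex-3-en-1-yl]hept-6-en-1-yl}oxy)dimethylsilane
Product: 11 methyl (3R)-3-(7-{[tert-butyl(dimethyl)silyl]oxy}-6,6-dimethylhept-1-en-2-yl)-6-oxoheptanoate, via methoxy hydroperoxide 10 (not isolated)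
Conditions: O3 (1.0 equiv), NaHCO3, CH2Cl2/MeOH, −78 °C; then Ac2O, Et3N, 0 → 23 °C
Reagents that add atoms: ozone, [O-][O+]=O; methanol, CO
Why: Ozone should attack the more electron-rich trisubstituted ring alkene first, and dehydration of the methanol-trapped carbonyl oxide at the former CH terminus (unsymmetrical ozonolysis) gives the methyl ester beside the methyl ketone; the hydroperoxide carbon of 10 is a transient, uncontrolled stereocentre.

**Step 6**
Reactants: 11 methyl (3R)-3-(7-{[tert-butyl(dimethyl)silyl]oxy}-6,6-dimethylhept-1-en-2-yl)-6-oxoheptanoate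
Product: 12 methyl (3R)-3-(7-{[tert-butyl(dimethyl)silyl]oxy}-6,6-dimethylhept-1-en-2-yl)-5-(2-methyl-1,3-dioxolan-2-yl)pentanoate
Conditions: Me3SiOCH2CH2OSiMe3, Me3SiOTf (cat.), CH2Cl2, −78 → −20 °C; pyridine
Reagents that add atoms: 1,2-bis(trimethylsilyloxy)ethane, C[Si](C)(C)OCCO[Si](C)(C)C
Why: Aprotic silyl-transfer ketalisation masks the ketone (needed for steps 7 and 11) without endangering the silyl ether or the 1,1-disubstituted alkene.

**Step 7**
Reactants: 12 methyl (3R)-3-(7-{[tert-butyl(dimethyl)silyl]oxy}-6,6-dimethylhept-1-en-2-yl)-5-(2-methyl-1,3-dioxolan-2-yl)pentanoate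
Product: 15 methyl (3S)-2-(diethoxyphosphoryl)-3-(7-{[tert-butyl(dimethyl)silyl]oxy}-6,6-dimethylhept-1-en-2-yl)-5-(2-methyl-1,3-dioxolan-2-yl)pentanoate (C2 epimers), via lithium ester enolate 13 (not isolated), via phosphonite 14 (not isolated)
Conditions: LiN(i-Pr)2 (1.1 equiv), THF, −78 °C; ClP(OEt)2, −78 → 0 °C; then 30% aq. H2O2, 0 °C
Reagents that add atoms: diethyl chlorophosphite, CCOP(Cl)OCC; hydrogen peroxide, OO
Why: C-phosphinylation of the ester enolate followed by oxidation of the phosphonite gives the α-phosphono ester; the new C8 stereocentre is uncontrolled and irrelevant because C8 becomes sp2 in step 11.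

**Step 8**
Reactants: 15 silyl ether phosphonate
Product: 16 methyl (3S)-2-(diethoxyphosphoryl)-3-(7-hydroxy-6,6-dimethylhept-1-en-2-yl)-5-(2-methyl-1,3-dioxolan-2-yl)pentanoate
Conditions: Bu4NF, AcOH, THF, 23 °C
Reagents that add atoms: none
Why: Buffered fluoride cleaves the primary silyl ether and should leave ketal, ester and phosphonate intact.

**Step 9**
Reactants: 16 primary alcohol
Product: 17 methyl (3S)-2-(diethoxyphosphoryl)-3-(6,6-dimethyl-7-oxohept-1-en-2-yl)-5-(2-methyl-1,3-dioxolan-2-yl)pentanoate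
Conditions: Dess–Martin periodinane, NaHCO3, CH2Cl2, 0 → 23 °C
Reagents that add atoms: none
Why: Dess–Martin oxidation of the neopentyl alcohol gives the non-enolisable C5 aldehyde under near-neutral conditions that do not deprotonate the phosphonoacetate.

**Step 10**
Reactants: 17 neopentyl aldehyde
Product: 18 methyl (3S)-2-(diethoxyphosphoryl)-3-[(7E)-6,6-dimethyl-9-oxonona-1,7-dien-2-yl]-5-(2-methyl-1,3-dioxolan-2-yl)pentanoate
Conditions: Ph3P=CHCHO (1.1 equiv), toluene, 90 °C
Reagents that add atoms: (triphenylphosphoranylidene)acetaldehyde, O=CC=P(c1ccccc1)(c1ccccc1)c1ccccc1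
Why: Wittig olefination with the stabilised formylmethylene ylide should give the (E)-enal (C5=C6–C7) under neutral conditions, the E geometry following from the reversible addition of a stabilised ylide.

**Step 11**
Reactants: 18 acyclic enal–alkene–phosphonoacetate
Product: 20 methyl (1S,4aR,8aR)-5,5,8a-trimethyl-1-[2-(2-methyl-1,3-dioxolan-2-yl)ethyl]-1,4,4a,5,6,7,8,8a-octahydronaphthalene-2-carboxylate, via monocyclic aldehyde 19 (not isolated)
Conditions: Fe(acac)3 (0.5 equiv), PhSiH3 (2.5 equiv), EtOH, 60 °C, dilute; evaporate; then K2CO3, 18-crown-6, toluene, 23 → 50 °C (same flask)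
Reagents that add atoms: none
Why: An iron hydride formed from Fe(acac)3 and PhSiH3 transfers a hydrogen atom to C20 of the only unactivated alkene, the nucleophilic tertiary C10 radical adds to C5 (β-carbon of the enal), and the enoxyl radical is reduced by divalent iron and protonated by ethanol to aldehyde 19; K2CO3 then deprotonates the C8 phosphonoacetate, which attacks the C7 aldehyde and expels diethyl phosphate. The closest known reaction types are the iron-mediated reductive alkene–acceptor (Giese) coupling and the intramolecular Horner–Wadsworth–Emmons olefination, here telescoped. Ring A closes 6-exo-trig through a chair transition state, and ring B closes by 6-exo-trig addition of the carbanion to the aldehyde followed by syn-elimination. C5 and C10 should be set trans because the chair places the C9 branch and the C6 arm equatorial and the C20 methyl axial; the absolute sense comes from C9, whose hydrogen points at the incoming enal while the bulky phosphonoacetate arm lies anti to the forming bond (Felkin-type), so that ring B closes with the C11 chain equatorial. The step needs chemoselective hydrogen-atom transfer, secured by the ketal and the absence of any other electron-rich alkene, and regioselective olefination, secured because only C8 is activated and both C8 epimers converge.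

**Step 12**
Reactants: 20 bicyclic enoate ketal
Product: 22 4-[(1S,4aR,8aR)-2-(hydroxymethyl)-5,5,8a-trimethyl-1,4,4a,5,6,7,8,8a-octahydronaphthalen-1-yl]butan-2-one, via ketal alcohol 21 (not isolated)
Conditions: i-Bu2AlH (2.5 equiv), CH2Cl2, −78 → 0 °C; then 1 M HCl, THF, 23 °C
Reagents that add atoms: water, O
Why: 1,2-Reduction of the enoate gives the C17 allylic alcohol and the acidic work-up hydrolyses the dioxolane to the C13 methyl ketone.

**Step 13**
Reactants: 22 keto alcohol
Product: 23 4-[(1S,4aR,8aR)-2-({[tert-butyl(dimethyl)silyl]oxy}methyl)-5,5,8a-trimethyl-1,4,4a,5,6,7,8,8a-octahydronaphthalen-1-yl]butan-2-one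
Conditions: TBSCl, imidazole, CH2Cl2, 23 °C
Reagents that add atoms: tert-butyldimethylsilyl chloride, CC(C)(C)[Si](C)(C)Cl
Why: Silylation of the C17 hydroxyl differentiates it from the C15 hydroxyl that is made in step 15.

**Step 14**
Reactants: 23 silyl ether ketone
Product: 24 ethyl (2E)-5-[(1S,4aR,8aR)-2-({[tert-butyl(dimethyl)silyl]oxy}methyl)-5,5,8a-trimethyl-1,4,4a,5,6,7,8,8a-octahydronaphthalen-1-yl]-3-methylpent-2-enoate
Conditions: (EtO)2P(O)CH2CO2Et, NaH, THF, 0 → 50 °C
Reagents that add atoms: triethyl phosphonoacetate, CCOC(=O)CP(=O)(OCC)OCC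
Why: Horner–Wadsworth–Emmons olefination of the methyl ketone should give mainly the E enoate (larger chain trans to the ester under reversible addition), the minor Z isomer being removed by chromatography.

**Step 15**
Reactants: 24 (E)-enoate
Product: 25 (2E)-5-[(1S,4aR,8aR)-2-({[tert-butyl(dimethyl)silyl]oxy}methyl)-5,5,8a-trimethyl-1,4,4a,5,6,7,8,8a-octahydronaphthalen-1-yl]-3-methylpent-2-en-1-ol
Conditions: i-Bu2AlH (2.2 equiv), CH2Cl2, −78 °C
Reagents that add atoms: none
Why: 1,2-Reduction of the enoate gives the C15 allylic alcohol with the alkene geometry retained.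

**Step 16**
Reactants: 26 16-bromohexadecanoic acid
Product: 27 16-bromohexadecan-1-ol
Conditions: BH3·THF, THF, 0 → 23 °C; aqueous work-up
Reagents that add atoms: none
Why: Borane reduces the carboxylic acid chemoselectively in the presence of the primary bromide.

**Step 17**
Reactants: 27 16-bromohexadecan-1-ol
Product: 28 [(16-bromohexadecyl)oxy](tert-butyl)dimethylsilane
Conditions: TBSCl, imidazole, CH2Cl2/DMF, 23 °C
Reagents that add atoms: tert-butyldimethylsilyl chloride, CC(C)(C)[Si](C)(C)Cl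
Why: Standard silylation protects the hydroxyl for Grignard formation and for the later esterification.

**Step 18**
Reactants: 28 [(16-bromohexadecyl)oxy](tert-butyl)dimethylsilane; 26 16-bromohexadecanoic acid
Product: 31 32-{[tert-butyl(dimethyl)silyl]oxy}dotriacontanoic acid, via Grignard reagent 29 (not isolated), via chloromagnesium carboxylate 30 (not isolated)
Conditions: 28, Mg, THF, 45 °C; separately 26, i-PrMgCl (1.0 equiv), THF, −20 °C; combine, Li2CuCl4 (3 mol%), −20 → 23 °C; aq. citric acid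
Reagents that add atoms: none
Why: Copper-catalysed sp3–sp3 cross-coupling of the alkyl Grignard reagent with the ω-bromo carboxylate joins two C16 units, the carboxylate salt being inert to the organocopper species.

**Step 19**
Reactants: 25 C15 allylic alcohol; 31 32-{[tert-butyl(dimethyl)silyl]oxy}dotriacontanoic acid
Product: 32 bis-silyl ether of the target (C17-O-TBS and ω-O-TBS)
Conditions: DCC, DMAP (cat.), CH2Cl2, 23 °C
Reagents that add atoms: none
Why: Steglich esterification acylates the only free hydroxyl (C15) under neutral conditions that do not isomerise the allylic system.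

**Step 20**
Reactants: 32 bis-silyl ether
Product: 33 (2E)-5-[(1S,4aR,8aR)-2-(hydroxymethyl)-5,5,8a-trimethyl-1,4,4a,5,6,7,8,8a-octahydronaphthalen-1-yl]-3-methylpent-2-en-1-yl 32-hydroxydotriacontanoate (target)
Conditions: HF·pyridine, pyridine, THF, 0 → 23 °C
Reagents that add atoms: none
Why: Buffered fluoride cleaves both primary silyl ethers and should leave the allylic ester and both trisubstituted alkenes untouched.

**Compound list**

1 | ethyl 2-methylpropanoate | CCOC(=O)C(C)C | starting material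
2 | 1,2-dibromoethane | BrCCBr | starting material
3 | lithium enolate of 1 | CCOC([O-])=C(C)C.[Li+] | intermediate
4 | ethyl 4-bromo-2,2-dimethylbutanoate | CCOC(=O)C(C)(C)CCBr | intermediate
5 | 4-bromo-2,2-dimethylbutan-1-ol | OCC(C)(C)CCBr | intermediate
6 | (4-bromo-2,2-dimethylbutoxy)(tert-butyl)dimethylsilane | CC(C)(C)[Si](C)(C)OCC(C)(C)CCBr | intermediate
7 | (R)-(+)-limonene, (4R)-1-methyl-4-(prop-1-en-2-yl)cyclohex-1-ene | CC1=CC[C@@H](CC1)C(C)=C | starting material
8 | 10-lithiolimonene, {2-[(1R)-4-methylcyclohex-3-en-1-yl]prop-2-en-1-yl}lithium | CC1=CC[C@@H](CC1)C(=C)C[Li] | intermediate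
9 | tert-butyl({2,2-dimethyl-6-[(1R)-4-methylcyclohex-3-en-1-yl]hept-6-en-1-yl}oxy)dimethylsilane | CC1=CC[C@@H](CC1)C(=C)CCCC(C)(C)CO[Si](C)(C)C(C)(C)C | intermediate
10 | (5R)-5-(7-{[tert-butyl(dimethyl)silyl]oxy}-6,6-dimethylhept-1-en-2-yl)-7-hydroperoxy-7-methoxyheptan-2-one (C7 epimers) | CC(=O)CC[C@@H](C(=C)CCCC(C)(C)CO[Si](C)(C)C(C)(C)C)CC(OC)OO | intermediate
11 | methyl (3R)-3-(7-{[tert-butyl(dimethyl)silyl]oxy}-6,6-dimethylhept-1-en-2-yl)-6-oxoheptanoate | CC(=O)CC[C@@H](C(=C)CCCC(C)(C)CO[Si](C)(C)C(C)(C)C)CC(=O)OC | intermediate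
12 | methyl (3R)-3-(7-{[tert-butyl(dimethyl)silyl]oxy}-6,6-dimethylhept-1-en-2-yl)-5-(2-methyl-1,3-dioxolan-2-yl)pentanoate | CC1(CC[C@@H](C(=C)CCCC(C)(C)CO[Si](C)(C)C(C)(C)C)CC(=O)OC)OCCO1 | intermediate
13 | lithium enolate of 12 | CC1(CC[C@@H](C(=C)CCCC(C)(C)CO[Si](C)(C)C(C)(C)C)C=C([O-])OC)OCCO1.[Li+] | intermediate
14 | methyl (3S)-2-(diethoxyphosphanyl)-3-(7-{[tert-butyl(dimethyl)silyl]oxy}-6,6-dimethylhept-1-en-2-yl)-5-(2-methyl-1,3-dioxolan-2-yl)pentanoate (C2 epimers) | CC1(CC[C@@H](C(=C)CCCC(C)(C)CO[Si](C)(C)C(C)(C)C)C(C(=O)OC)P(OCC)OCC)OCCO1 | intermediate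
15 | methyl (3S)-2-(diethoxyphosphoryl)-3-(7-{[tert-butyl(dimethyl)silyl]oxy}-6,6-dimethylhept-1-en-2-yl)-5-(2-methyl-1,3-dioxolan-2-yl)pentanoate (C2 epimers) | CC1(CC[C@@H](C(=C)CCCC(C)(C)CO[Si](C)(C)C(C)(C)C)C(C(=O)OC)P(=O)(OCC)OCC)OCCO1 | intermediate
16 | methyl (3S)-2-(diethoxyphosphoryl)-3-(7-hydroxy-6,6-dimethylhept-1-en-2-yl)-5-(2-methyl-1,3-dioxolan-2-yl)pentanoate | CC1(CC[C@@H](C(=C)CCCC(C)(C)CO)C(C(=O)OC)P(=O)(OCC)OCC)OCCO1 | intermediate
17 | methyl (3S)-2-(diethoxyphosphoryl)-3-(6,6-dimethyl-7-oxohept-1-en-2-yl)-5-(2-methyl-1,3-dioxolan-2-yl)pentanoate | CC1(CC[C@@H](C(=C)CCCC(C)(C)C=O)C(C(=O)OC)P(=O)(OCC)OCC)OCCO1 | intermediate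
18 | methyl (3S)-2-(diethoxyphosphoryl)-3-[(7E)-6,6-dimethyl-9-oxonona-1,7-dien-2-yl]-5-(2-methyl-1,3-dioxolan-2-yl)pentanoate | CC1(CC[C@@H](C(=C)CCCC(C)(C)/C=C/C=O)C(C(=O)OC)P(=O)(OCC)OCC)OCCO1 | intermediate
19 | methyl (3S)-2-(diethoxyphosphoryl)-5-(2-methyl-1,3-dioxolan-2-yl)-3-[(1R,2R)-1,3,3-trimethyl-2-(2-oxoethyl)cyclohexyl]pentanoate (ring A closed; methyl axial, both chains equatorial) | CC3(CC[C@H](C(C(=O)OC)P(=O)(OCC)OCC)[C@]1(C)CCCC(C)(C)[C@H]1CC=O)OCCO3 | intermediate
20 | methyl (1S,4aR,8aR)-5,5,8a-trimethyl-1-[2-(2-methyl-1,3-dioxolan-2-yl)ethyl]-1,4,4a,5,6,7,8,8a-octahydronaphthalene-2-carboxylate | CC3(CC[C@@H]1C(C(=O)OC)=CC[C@@H]2C(C)(C)CCC[C@@]12C)OCCO3 | intermediate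
21 | {(1S,4aR,8aR)-5,5,8a-trimethyl-1-[2-(2-methyl-1,3-dioxolan-2-yl)ethyl]-1,4,4a,5,6,7,8,8a-octahydronaphthalen-2-yl}methanol | CC3(CC[C@@H]1C(CO)=CC[C@@H]2C(C)(C)CCC[C@@]12C)OCCO3 | intermediate
22 | 4-[(1S,4aR,8aR)-2-(hydroxymethyl)-5,5,8a-trimethyl-1,4,4a,5,6,7,8,8a-octahydronaphthalen-1-yl]butan-2-one | CC(=O)CC[C@@H]1C(CO)=CC[C@@H]2C(C)(C)CCC[C@@]12C | intermediate
23 | 4-[(1S,4aR,8aR)-2-({[tert-butyl(dimethyl)silyl]oxy}methyl)-5,5,8a-trimethyl-1,4,4a,5,6,7,8,8a-octahydronaphthalen-1-yl]butan-2-one | CC(=O)CC[C@@H]1C(CO[Si](C)(C)C(C)(C)C)=CC[C@@H]2C(C)(C)CCC[C@@]12C | intermediate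
24 | ethyl (2E)-5-[(1S,4aR,8aR)-2-({[tert-butyl(dimethyl)silyl]oxy}methyl)-5,5,8a-trimethyl-1,4,4a,5,6,7,8,8a-octahydronaphthalen-1-yl]-3-methylpent-2-enoate | CCOC(=O)/C=C(\C)CC[C@@H]1C(CO[Si](C)(C)C(C)(C)C)=CC[C@@H]2C(C)(C)CCC[C@@]12C | intermediate
25 | (2E)-5-[(1S,4aR,8aR)-2-({[tert-butyl(dimethyl)silyl]oxy}methyl)-5,5,8a-trimethyl-1,4,4a,5,6,7,8,8a-octahydronaphthalen-1-yl]-3-methylpent-2-en-1-ol | OC/C=C(\C)CC[C@@H]1C(CO[Si](C)(C)C(C)(C)C)=CC[C@@H]2C(C)(C)CCC[C@@]12C | intermediate
26 | 16-bromohexadecanoic acid | OC(=O)CCCCCCCCCCCCCCCBr | starting material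
27 | 16-bromohexadecan-1-ol | OCCCCCCCCCCCCCCCCBr | intermediate
28 | [(16-bromohexadecyl)oxy](tert-butyl)dimethylsilane | CC(C)(C)[Si](C)(C)OCCCCCCCCCCCCCCCCBr | intermediate
29 | bromo(16-{[tert-butyl(dimethyl)silyl]oxy}hexadecyl)magnesium | CC(C)(C)[Si](C)(C)OCCCCCCCCCCCCCCCC[Mg]Br | intermediate
30 | chloromagnesium 16-bromohexadecanoate | BrCCCCCCCCCCCCCCCC(=O)O[Mg]Cl | intermediate
31 | 32-{[tert-butyl(dimethyl)silyl]oxy}dotriacontanoic acid | CC(C)(C)[Si](C)(C)OCCCCCCCCCCCCCCCCCCCCCCCCCCCCCCCC(=O)O | intermediate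
32 | (2E)-5-[(1S,4aR,8aR)-2-({[tert-butyl(dimethyl)silyl]oxy}methyl)-5,5,8a-trimethyl-1,4,4a,5,6,7,8,8a-octahydronaphthalen-1-yl]-3-methylpent-2-en-1-yl 32-{[tert-butyl(dimethyl)silyl]oxy}dotriacontanoate | C/C(=C\COC(=O)CCCCCCCCCCCCCCCCCCCCCCCCCCCCCCCO[Si](C)(C)C(C)(C)C)CC[C@@H]1C(CO[Si](C)(C)C(C)(C)C)=CC[C@@H]2C(C)(C)CCC[C@@]12C | intermediate
33 | (2E)-5-[(1S,4aR,8aR)-2-(hydroxymethyl)-5,5,8a-trimethyl-1,4,4a,5,6,7,8,8a-octahydronaphthalen-1-yl]-3-methylpent-2-en-1-yl 32-hydroxydotriacontanoate | C/C(=C\COC(=O)CCCCCCCCCCCCCCCCCCCCCCCCCCCCCCCO)CC[C@@H]1C(CO)=CC[C@@H]2C(C)(C)CCC[C@@]12C | target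

**Step count.** Total: 20 steps. Longest linear sequence: 17 steps (steps 1–15, 19, 20).

**Steps most likely to fail**

1. Step 11. The C10 radical may be quenched by a second hydrogen-atom transfer before it reaches the hindered C5, and the facial discrimination exerted by C9 at the radical centre may be modest. Fallback (sets out from 16, returns at 19 and so at 20): the radical is generated by photoredox decarboxylation instead of hydrogen-atom transfer. Mukaiyama hydration of the 1,1-disubstituted alkene of 16 (Co(acac)2, PhSiH3, O2) should give the tertiary alcohol F1. Dess–Martin oxidation of its primary hydroxyl only gives the hydroxy aldehyde F2, and the Wittig reaction of step 10 gives the hydroxy enal F3. Acylation of the tertiary hydroxyl with chloro N-phthalimidoyl oxalate gives the mixed oxalate F4. Visible-light reduction (Ru(bpy)3(PF6)2, Hantzsch ester, i-Pr2NEt·HBF4, 23 °C) should release the same C10 radical without a metal hydride present, which cyclises to 19; K2CO3/18-crown-6 then gives 20. The lower temperature should also sharpen the facial preference.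

2. Step 5. Chemoselectivity may be lost if ozone also cleaves the 1,1-disubstituted C10=C20 alkene. Fallback (sets out from 9, returns at 11): mCPBA (1.0 equiv, 0 °C) epoxidises the trisubstituted ring alkene selectively to the epoxide F5. HIO4 in aqueous THF cleaves it to the keto aldehyde F6. Pinnick oxidation (NaClO2, NaH2PO4, 2-methylbut-2-ene) gives the keto acid F7, and Me3SiCHN2 in MeOH gives 11.

3. Step 14. E selectivity may erode in the olefination of the methyl ketone. Fallback (sets out from 23, returns at 25, bypassing 24): kinetic enolisation and phosphorylation (LiN(i-Pr)2, then ClP(O)(OEt)2) gives the enol phosphate F8, which further LiN(i-Pr)2 eliminates to the terminal alkyne F9. Zirconium-catalysed syn-carboalumination (Me3Al, Cp2ZrCl2) gives the (E)-alkenylalane F10, which after n-BuLi is trapped with paraformaldehyde to give 25 with the geometry fixed by the syn addition.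

**Further compounds**

F1 | step 11 | methyl (3S)-2-(diethoxyphosphoryl)-3-(2,7-dihydroxy-6,6-dimethylheptan-2-yl)-5-(2-methyl-1,3-dioxolan-2-yl)pentanoate | CC1(CC[C@@H](C(C)(O)CCCC(C)(C)CO)C(C(=O)OC)P(=O)(OCC)OCC)OCCO1
F2 | step 11 | methyl (3S)-2-(diethoxyphosphoryl)-3-(2-hydroxy-6,6-dimethyl-7-oxoheptan-2-yl)-5-(2-methyl-1,3-dioxolan-2-yl)pentanoate | CC1(CC[C@@H](C(C)(O)CCCC(C)(C)C=O)C(C(=O)OC)P(=O)(OCC)OCC)OCCO1
F3 | step 11 | methyl (3S)-2-(diethoxyphosphoryl)-3-[(7E)-2-hydroxy-6,6-dimethyl-9-oxonon-7-en-2-yl]-5-(2-methyl-1,3-dioxolan-2-yl)pentanoate | CC1(CC[C@@H](C(C)(O)CCCC(C)(C)/C=C/C=O)C(C(=O)OC)P(=O)(OCC)OCC)OCCO1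
F4 | step 11 | N-phthalimidoyl oxalate of the tertiary alcohol F3 | CC1(CC[C@@H](C(C)(OC(=O)C(=O)ON2C(=O)c3ccccc3C2=O)CCCC(C)(C)/C=C/C=O)C(C(=O)OC)P(=O)(OCC)OCC)OCCO1
F5 | step 5 | ring 1,2-epoxide of 9 (epoxide epimers) | CC12OC1C[C@@H](CC2)C(=C)CCCC(C)(C)CO[Si](C)(C)C(C)(C)C
F6 | step 5 | (3R)-3-(7-{[tert-butyl(dimethyl)silyl]oxy}-6,6-dimethylhept-1-en-2-yl)-6-oxoheptanal | CC(=O)CC[C@@H](C(=C)CCCC(C)(C)CO[Si](C)(C)C(C)(C)C)CC=O
F7 | step 5 | (3R)-3-(7-{[tert-butyl(dimethyl)silyl]oxy}-6,6-dimethylhept-1-en-2-yl)-6-oxoheptanoic acid | CC(=O)CC[C@@H](C(=C)CCCC(C)(C)CO[Si](C)(C)C(C)(C)C)CC(=O)O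
F8 | step 14 | diethyl enol phosphate of ketone 23 (terminal enol) | C=C(OP(=O)(OCC)OCC)CC[C@@H]1C(CO[Si](C)(C)C(C)(C)C)=CC[C@@H]2C(C)(C)CCC[C@@]12C
F9 | step 14 | terminal alkyne, tert-butyl{[(1S,4aR,8aR)-1-(but-3-yn-1-yl)-5,5,8a-trimethyl-1,4,4a,5,6,7,8,8a-octahydronaphthalen-2-yl]methoxy}dimethylsilane | C#CCC[C@@H]1C(CO[Si](C)(C)C(C)(C)C)=CC[C@@H]2C(C)(C)CCC[C@@]12C
F10 | step 14 | (E)-alkenyl(dimethyl)alane from F9 | C[Al](C)/C=C(\C)CC[C@@H]1C(CO[Si](C)(C)C(C)(C)C)=CC[C@@H]2C(C)(C)CCC[C@@]12C
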